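**Retrosynthetic overview**
1. Target 25 ⇐ angeloylation of the C3 hydroxyl and desilylation of macrocycle 21, which already carries the C6 acetate.
2. 21 ⇐ C9–C10 disconnection of the ten-membered carbocycle (C1–C10). This bond joins the unfunctionalised C9 methylene to the methyl-bearing sp2 carbon C10 of the E C1=C10 alkene and lies across the ring from the five contiguous stereocentres C3–C7, so all of them can be set on an open chain (19) and the ring closed by 9-BBN hydroboration of C8=C9 and intramolecular B-alkyl Suzuki coupling with the C10 vinyl iodide.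
3. 19 ⇐ C4–C5 oxirane by C6-hydroxyl-directed epoxidation of trienol 17; 17 ⇐ C6–C7 by anti-selective γ-isopropylallylboration of enal 11.
4. 11 ⇐ hydrozirconation–iodination of a methylalkyne, built by C2–C3 propargylation of the C5 enal 2 from prenyl acetate 1.
5. Ring order: oxirane first (step 11), ten-membered carbocycle last (step 13).

Key step: step 13

Remark: germacrane locants (C1–C10, C14 = methyl on C10, C15 = methyl on C4) are used for all intermediates; the sense of induction of the phosphoric acid in steps 2 and 10 is assigned by analogy with aryl and alkenyl aldehydes (R acid giving R carbinols) and would be checked on 4 by Mosher ester analysis, the enantiomeric acid being used if it proved reversed.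

**Route**

Step 1
Reactants: 1 prenyl acetate
Product: 2 (2E)-3-methyl-4-oxobut-2-en-1-yl acetate
Conditions: SeO2 (1.2 equiv), 1,4-dioxane, 80 °C
Reagents that add atoms: selenium dioxide, O=[Se]=O
Why: Riley allylic oxidation (ene reaction, then 2,3-sigmatropic shift) attacks the E methyl group of the trisubstituted alkene and over-oxidation of the allylic alcohol gives the E enal, whose CHO carbon becomes C3 and whose CH2OAc carbon becomes C6.

Step 2
Reactants: 2 (2E)-3-methyl-4-oxobut-2-en-1-yl acetate; 3 allenylboronic acid pinacol ester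
Product: 4 (2E,4S)-4-hydroxy-3-methylhept-2-en-6-yn-1-yl acetate
Conditions: (S)-TRIP [(S)-3,3'-bis(2,4,6-triisopropylphenyl)-1,1'-binaphthyl-2,2'-diyl hydrogen phosphate] (5 mol%), 4 Å MS, toluene, −20 °C; aqueous work-up
Reagents that add atoms: none
Why: Chiral phosphoric acid-catalysed propargylation with an allenylboronate runs through a six-membered cyclic transition state (attack through the allene terminus, so only the homopropargylic alcohol forms) in which the acid binds the boronate oxygen and the formyl hydrogen, so the catalyst sets C3, expected S by addition to the Si face of the enal.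

Step 3
Reactants: 4 (2E,4S)-4-hydroxy-3-methylhept-2-en-6-yn-1-yl acetate
Product: 5 (2E,4S)-4-[(tert-butyldimethylsilyl)oxy]-3-methylhept-2-en-6-yn-1-yl acetate
Conditions: TBSCl, imidazole, DMF, rt
Reagents that add atoms: tert-butyldimethylsilyl chloride, CC(C)(C)[Si](C)(C)Cl
Why: Standard imidazole-promoted silylation of a secondary alcohol that leaves C3 and the acetate untouched.

Step 4
Reactants: 5 (2E,4S)-4-[(tert-butyldimethylsilyl)oxy]-3-methylhept-2-en-6-yn-1-yl acetate
Product: 6 (2E,4S)-4-[(tert-butyldimethylsilyl)oxy]-3-methylhept-2-en-6-yn-1-ol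
Conditions: K2CO3 (0.2 equiv), MeOH, 0 °C
Reagents that add atoms: none
Why: Base-catalysed methanolysis (transesterification) removes the primary allylic acetate without affecting the silyl ether or the terminal alkyne.

Step 5
Reactants: 6 (2E,4S)-4-[(tert-butyldimethylsilyl)oxy]-3-methylhept-2-en-6-yn-1-ol
Product: 8 (2E,4S)-4-[(tert-butyldimethylsilyl)oxy]-3-methyloct-2-en-6-yn-1-ol, via dilithio derivative 7 (not isolated)
Conditions: n-BuLi (2.1 equiv), THF, −78 to −20 °C; MeI (1.05 equiv), −78 °C to rt; H2O
Reagents that add atoms: iodomethane, CI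
Why: C-alkylation of an alkynol dianion, in which the acetylide carbon is far more nucleophilic towards one equivalent of iodomethane in THF than the lithium alkoxide, installs C14.

Step 6
Reactants: 8 (2E,4S)-4-[(tert-butyldimethylsilyl)oxy]-3-methyloct-2-en-6-yn-1-ol
Product: 10 (2E,4S,6E)-4-[(tert-butyldimethylsilyl)oxy]-7-iodo-3-methylocta-2,6-dien-1-ol, via alkenylzirconocene chloride 9 (not isolated)
Conditions: Cp2Zr(H)Cl (3 equiv), THF, rt then 45 °C; I2, THF, 0 °C; aqueous work-up
Reagents that add atoms: iodine, II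
Why: Hydrozirconation–iodination: syn addition of Zr–H to the methylalkyne equilibrates under excess reagent to the isomer with zirconium on the less hindered methyl-bearing C10, and iodinolysis with retention gives the E vinyl iodide; one equivalent is consumed by the hydroxyl group and the trisubstituted C4=C5 alkene does not react.

Step 7
Reactants: 10 (2E,4S,6E)-4-[(tert-butyldimethylsilyl)oxy]-7-iodo-3-methylocta-2,6-dien-1-ol
Product: 11 (2E,4S,6E)-4-[(tert-butyldimethylsilyl)oxy]-7-iodo-3-methylocta-2,6-dienal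
Conditions: MnO2, CH2Cl2, rt
Reagents that add atoms: none
Why: MnO2 oxidation is selective for the primary allylic alcohol, keeps the E geometry and leaves the vinyl iodide and silyl ether alone.

Step 8
Reactants: 12 3-methylbut-1-yne; 13 pinacolborane
Product: 14 (E)-2-(3-methylbut-1-en-1-yl)-4,4,5,5-tetramethyl-1,3,2-dioxaborolane
Conditions: Cp2Zr(H)Cl (5 mol%), Et3N (10 mol%), neat, 60 °C, sealed tube
Reagents that add atoms: none
Why: Zirconocene-catalysed hydroboration of a terminal alkyne is a syn, anti-Markovnikov addition and gives the E alkenylboronate.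

Step 9
Reactants: 14 (E)-2-(3-methylbut-1-en-1-yl)-4,4,5,5-tetramethyl-1,3,2-dioxaborolane
Product: 16 (E)-2-(4-methylpent-2-en-1-yl)-4,4,5,5-tetramethyl-1,3,2-dioxaborolane, via chloromethyl borate complex 15 (not isolated)
Conditions: ICH2Cl, n-BuLi, THF, −78 °C to rt
Reagents that add atoms: chloroiodomethane, ClCI
Why: Matteson homologation: (chloromethyl)lithium made in situ adds to boron and 1,2-migration of the alkenyl group with loss of chloride inserts one CH2, giving the allylboronate with the E geometry unchanged.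

Step 10
Reactants: 11 (2E,4S,6E)-4-[(tert-butyldimethylsilyl)oxy]-7-iodo-3-methylocta-2,6-dienal; 16 (E)-2-(4-methylpent-2-en-1-yl)-4,4,5,5-tetramethyl-1,3,2-dioxaborolane
Product: 17 (3S,4S,5E,7S,9E)-7-[(tert-butyldimethylsilyl)oxy]-10-iodo-6-methyl-3-(propan-2-yl)undeca-1,5,9-trien-4-ol
Conditions: (S)-TRIP (10 mol%), 4 Å MS, toluene, −30 to 0 °C; aqueous work-up
Reagents that add atoms: none
Why: Phosphoric acid-catalysed allylboration through a closed chair (Zimmerman–Traxler) transition state, in which the E geometry of 16 gives the anti C6/C7 relationship and the S acid is expected to direct addition to the Si face of the aldehyde (C6 S, hence C7 S), the remote C3 centre having no influence.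

Step 11
Reactants: 17 (3S,4S,5E,7S,9E)-7-[(tert-butyldimethylsilyl)oxy]-10-iodo-6-methyl-3-(propan-2-yl)undeca-1,5,9-trien-4-ol
Product: 18 (3S,4S,5R,6S,7S,9E)-7-[(tert-butyldimethylsilyl)oxy]-5,6-epoxy-10-iodo-6-methyl-3-(propan-2-yl)undeca-1,9-dien-4-ol
Conditions: mCPBA (1.1 equiv), NaHCO3, CH2Cl2, 0 °C
Reagents that add atoms: 3-chloroperoxybenzoic acid, OOC(=O)c1cccc(Cl)c1
Why: Hydroxyl-directed (Henbest) peracid epoxidation, in which A1,3 strain between the C6 carbinol and the cis C15 methyl holds the C6–H in the alkene plane so that the hydrogen-bonded peracid attacks the face syn to the hydroxyl and gives the threo epoxy alcohol (both oxirane carbons set together by stereospecific syn addition to the E alkene), the directed trisubstituted C4=C5 alkene reacting much faster than the monosubstituted C8=C9 alkene and the iodoalkene.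

Step 12
Reactants: 18 (3S,4S,5R,6S,7S,9E)-7-[(tert-butyldimethylsilyl)oxy]-5,6-epoxy-10-iodo-6-methyl-3-(propan-2-yl)undeca-1,9-dien-4-ol
Product: 19 (3S,4S,5R,6S,7S,9E)-7-[(tert-butyldimethylsilyl)oxy]-5,6-epoxy-10-iodo-6-methyl-3-(propan-2-yl)undeca-1,9-dien-4-yl acetate
Conditions: Ac2O, pyridine, DMAP (cat.), CH2Cl2, 0 °C to rt
Reagents that add atoms: acetic anhydride, CC(=O)OC(C)=O
Why: Routine acylation of the secondary alcohol, done now so that the final C6 ester is in place and no selective deprotection is needed later on the acid-sensitive epoxy-cyclodecene.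

Step 13
Reactants: 19 (3S,4S,5R,6S,7S,9E)-7-[(tert-butyldimethylsilyl)oxy]-5,6-epoxy-10-iodo-6-methyl-3-(propan-2-yl)undeca-1,9-dien-4-yl acetate
Product: 21 (1(10)E,3S,4S,5R,6S,7R)-3-[(tert-butyldimethylsilyl)oxy]-4,5-epoxygermacr-1(10)-en-6-yl acetate, via C9 alkylborane 20 (not isolated)
Conditions: 9-BBN dimer (1.5 equiv B–H), THF, rt; then syringe-pump addition to Pd(dppf)Cl2 (20 mol%), AsPh3 (40 mol%), Cs2CO3 (3 equiv), DMF/THF/H2O, rt, final concentration about 1 mM
Reagents that add atoms: none
Why: 9-BBN adds anti-Markovnikov only to the monosubstituted C8=C9 alkene (the iodoalkene is trisubstituted and deactivated, epoxide and acetate are inert at rt) to give the primary C9 borane 20; base forms its borate, zerovalent palladium inserts into the C10–I bond with retention, and intramolecular transmetalation followed by reductive elimination forms C9–C10, which is the B-alkyl Suzuki–Miyaura macrocyclisation known for cycloalkenes with an E trisubstituted double bond. The ten-membered carbocycle closes by reductive elimination from an eleven-membered alkyl(alkenyl)palladacycle, an sp3–sp2 closure at a bond remote from C3–C7. No stereocentre is created, and the E geometry of C1=C10 is carried over from the vinyl iodide because oxidative addition and reductive elimination are stereoretentive. Ring closure has to win over oligomerisation, which slow addition of 20 at high dilution and the conformational restriction by the trans epoxide and its two flanking oxygen substituents are meant to secure. The arsine ligand and the wide bite angle of dppf favour transmetalation and reductive elimination over beta-hydride elimination, and the carbonate base at rt should leave acetate, epoxide and silyl ether intact.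

Step 14
Reactants: 21 (1(10)E,3S,4S,5R,6S,7R)-3-[(tert-butyldimethylsilyl)oxy]-4,5-epoxygermacr-1(10)-en-6-yl acetate
Product: 22 (1(10)E,3S,4R,5R,6S,7R)-4,5-epoxy-3-hydroxygermacr-1(10)-en-6-yl acetate
Conditions: TBAF, AcOH (1:1), THF, rt
Reagents that add atoms: none
Why: Fluoride desilylation buffered with acetic acid stays near neutral, so neither acetate migration through a free C3 alkoxide nor acid-induced transannular opening of the epoxide by the C1=C10 alkene is opened up.

Step 15
Reactants: 22 (1(10)E,3S,4R,5R,6S,7R)-4,5-epoxy-3-hydroxygermacr-1(10)-en-6-yl acetate; 23 angelic acid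
Product: 25 (1(10)E,3S,4R,5R,6S,7R)-6-acetoxy-4,5-epoxygermacr-1(10)-en-3-yl (Z)-2-methylbut-2-enoate (CNP0180504.1), via mixed anhydride 24 (not isolated)
Conditions: 2,4,6-trichlorobenzoyl chloride, Et3N, toluene, rt; then 22, 80 °C
Reagents that add atoms: none
Why: Yamaguchi-type mixed-anhydride esterification run without a nucleophilic amine catalyst, so that no conjugate addition–elimination path from the Z (angelate) to the E (tiglate) ester is opened, the alcohol attacking the less hindered angeloyl carbonyl of 24.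

**Compound list**
1 | prenyl acetate | CC(C)=CCOC(C)=O | starting material
2 | (2E)-3-methyl-4-oxobut-2-en-1-yl acetate | CC(=O)OC/C=C(\C)C=O | intermediate
3 | allenylboronic acid pinacol ester | C=C=CB1OC(C)(C)C(C)(C)O1 | starting material
4 | (2E,4S)-4-hydroxy-3-methylhept-2-en-6-yn-1-yl acetate | C#CC[C@H](O)/C(C)=C/COC(C)=O | intermediate
5 | (2E,4S)-4-[(tert-butyldimethylsilyl)oxy]-3-methylhept-2-en-6-yn-1-yl acetate | C#CC[C@H](O[Si](C)(C)C(C)(C)C)/C(C)=C/COC(C)=O | intermediate
6 | (2E,4S)-4-[(tert-butyldimethylsilyl)oxy]-3-methylhept-2-en-6-yn-1-ol | C#CC[C@H](O[Si](C)(C)C(C)(C)C)/C(C)=C/CO | intermediate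
7 | dilithio derivative of 6 (lithium alkoxide and lithium acetylide) | [Li]C#CC[C@H](O[Si](C)(C)C(C)(C)C)/C(C)=C/CO[Li] | intermediate
8 | (2E,4S)-4-[(tert-butyldimethylsilyl)oxy]-3-methyloct-2-en-6-yn-1-ol | CC#CC[C@H](O[Si](C)(C)C(C)(C)C)/C(C)=C/CO | intermediate
9 | alkenylzirconocene chloride from 8 (Zr on C10, E; hydroxyl as zirconium alkoxide) | C/C(=C\C[C@H](O[Si](C)(C)C(C)(C)C)/C(C)=C/CO[Zr](Cl)(C1C=CC=C1)C1C=CC=C1)[Zr](Cl)(C1C=CC=C1)C1C=CC=C1 | intermediate
10 | (2E,4S,6E)-4-[(tert-butyldimethylsilyl)oxy]-7-iodo-3-methylocta-2,6-dien-1-ol | I/C(C)=C/C[C@H](O[Si](C)(C)C(C)(C)C)/C(C)=C/CO | intermediate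
11 | (2E,4S,6E)-4-[(tert-butyldimethylsilyl)oxy]-7-iodo-3-methylocta-2,6-dienal | I/C(C)=C/C[C@H](O[Si](C)(C)C(C)(C)C)/C(C)=C/C=O | intermediate
12 | 3-methylbut-1-yne | CC(C)C#C | starting material
13 | pinacolborane | CC1(C)OBOC1(C)C | starting material
14 | (E)-2-(3-methylbut-1-en-1-yl)-4,4,5,5-tetramethyl-1,3,2-dioxaborolane | CC(C)/C=C/B1OC(C)(C)C(C)(C)O1 | intermediate
15 | lithium (chloromethyl)[(E)-3-methylbut-1-en-1-yl]pinacolborate | [Li+].ClC[B-]1(/C=C/C(C)C)OC(C)(C)C(C)(C)O1 | intermediate
16 | (E)-2-(4-methylpent-2-en-1-yl)-4,4,5,5-tetramethyl-1,3,2-dioxaborolane | CC(C)/C=C/CB1OC(C)(C)C(C)(C)O1 | intermediate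
17 | (3S,4S,5E,7S,9E)-7-[(tert-butyldimethylsilyl)oxy]-10-iodo-6-methyl-3-(propan-2-yl)undeca-1,5,9-trien-4-ol | I/C(C)=C/C[C@H](O[Si](C)(C)C(C)(C)C)/C(C)=C/[C@@H](O)[C@@H](C(C)C)C=C | intermediate
18 | (3S,4S,5R,6S,7S,9E)-7-[(tert-butyldimethylsilyl)oxy]-5,6-epoxy-10-iodo-6-methyl-3-(propan-2-yl)undeca-1,9-dien-4-ol | I/C(C)=C/C[C@H](O[Si](C)(C)C(C)(C)C)[C@@]1(C)O[C@@H]1[C@@H](O)[C@@H](C(C)C)C=C | intermediate
19 | (3S,4S,5R,6S,7S,9E)-7-[(tert-butyldimethylsilyl)oxy]-5,6-epoxy-10-iodo-6-methyl-3-(propan-2-yl)undeca-1,9-dien-4-yl acetate (open-chain precursor: C3 OTBS, C6 OAc, C7 isopropyl, C8=C9 vinyl, C10 E vinyl iodide) | I/C(C)=C/C[C@H](O[Si](C)(C)C(C)(C)C)[C@@]1(C)O[C@@H]1[C@@H](OC(C)=O)[C@@H](C(C)C)C=C | intermediate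
20 | B-alkyl-9-borabicyclo[3.3.1]nonane from 19 (boron on C9) | I/C(C)=C/C[C@H](O[Si](C)(C)C(C)(C)C)[C@@]1(C)O[C@@H]1[C@@H](OC(C)=O)[C@@H](C(C)C)CCB1C2CCCC1CCC2 | intermediate
21 | (1(10)E,3S,4S,5R,6S,7R)-3-[(tert-butyldimethylsilyl)oxy]-4,5-epoxygermacr-1(10)-en-6-yl acetate | CC(C)(C)[Si](C)(C)O[C@H]1C/C=C(\C)CC[C@H](C(C)C)[C@H](OC(C)=O)[C@H]2O[C@]12C | intermediate
22 | (1(10)E,3S,4R,5R,6S,7R)-4,5-epoxy-3-hydroxygermacr-1(10)-en-6-yl acetate | O[C@H]1C/C=C(\C)CC[C@H](C(C)C)[C@H](OC(C)=O)[C@H]2O[C@]12C | intermediate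
23 | angelic acid, (Z)-2-methylbut-2-enoic acid | C/C=C(/C)C(=O)O | starting material
24 | angelic 2,4,6-trichlorobenzoic anhydride | C/C=C(/C)C(=O)OC(=O)c1c(Cl)cc(Cl)cc1Cl | intermediate
25 | (1(10)E,3S,4R,5R,6S,7R)-6-acetoxy-4,5-epoxygermacr-1(10)-en-3-yl (Z)-2-methylbut-2-enoate, CNP0180504.1 | C/C=C(/C)C(=O)O[C@H]1C/C=C(\C)CC[C@H](C(C)C)[C@H](OC(C)=O)[C@H]2O[C@]12C | target

**Count and risks**

Total step count: 15. Longest linear sequence: 13 steps (steps 1–7 and 10–15, from prenyl acetate); boronate 16 is made in a two-step side branch (steps 8–9).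

Steps most likely to fail:

1. Step 13. Closure of a ten-membered ring is slow, so intermolecular coupling to oligomers, protodeboronation or beta-hydride elimination from the alkylpalladium may overtake cyclisation. Fallback (sets out from 19, returns at 21): the C9–C10 bond is made by an intramolecular Negishi coupling, whose alkylzinc transmetalates without base or water. 19 is hydroborated as before and the borane 20 is oxidised (NaBO3·4H2O, THF/H2O) to the primary alcohol F1. Appel iodination (I2, PPh3, imidazole, CH2Cl2, 0 °C) gives the primary iodide F2. Zinc dust (activated with 1,2-dibromoethane and TMSCl, DMA, 35 °C) inserts into the sp3 C–I bond only and gives the alkylzinc iodide F3, which is added slowly to Pd(PPh3)4 in THF at high dilution to give 21.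

2. Step 10. The γ-isopropyl boronate is hindered and the β,β-disubstituted enal is a weak electrophile, so the catalysed pathway may slow down enough for uncatalysed background addition to erode facial selectivity. Fallback (sets out from 11, returns at 17): C6–C7 is formed by an auxiliary-controlled anti-aldol reaction and the vinyl group is built afterwards. Isovaleryl chloride and (S)-4-benzyloxazolidin-2-one (n-BuLi, THF, −78 °C) give the imide F4. The MgCl2-catalysed Evans anti-aldol addition of F4 to 11 (MgCl2, Et3N, TMSCl, EtOAc, rt) should give the silylated aldol adduct F5 through the chelated Z enolate (facial sense as in chelate-controlled alkylations of this auxiliary), and brief acidic methanolysis frees the aldol F6 with the C6/C7 configuration of 17. TESCl and imidazole give the triethylsilyl ether F7, LiBH4 (THF, MeOH, 0 °C) removes the auxiliary and gives the primary alcohol F8, Dess–Martin oxidation gives the aldehyde F9, Wittig methylenation (Ph3P=CH2, THF, 0 °C) gives the triene F10, and selective cleavage of the triethylsilyl ether (PPTS, MeOH, 0 °C) returns 17.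

3. Step 11. The silyloxy stereocentre C3 next to C4 may disturb the A1,3-controlled conformation or shield the hydroxyl-bearing face, lowering facial selectivity, and over-oxidation at the other alkenes is conceivable. Fallback (sets out from 10, returns at 18): the oxirane is installed under reagent control before C6–C7 is made. Sharpless asymmetric epoxidation of 10 (Ti(OiPr)4, D-(−)-diethyl tartrate, t-BuOOH, 4 Å MS, CH2Cl2, −20 °C) gives the epoxy alcohol F11, Dess–Martin oxidation (NaHCO3, CH2Cl2) gives the epoxy aldehyde F12, and addition of 16 under the conditions of step 10 (catalyst control of the aldehyde face, anti from the E boronate) gives 18 directly.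

**Further compounds**
F1 | step 13 | C9 primary alcohol from hydroboration–oxidation of 19 | I/C(C)=C/C[C@H](O[Si](C)(C)C(C)(C)C)[C@@]1(C)O[C@@H]1[C@@H](OC(C)=O)[C@@H](C(C)C)CCO
F2 | step 13 | C9 primary iodide | I/C(C)=C/C[C@H](O[Si](C)(C)C(C)(C)C)[C@@]1(C)O[C@@H]1[C@@H](OC(C)=O)[C@@H](C(C)C)CCI
F3 | step 13 | C9 alkylzinc iodide | I/C(C)=C/C[C@H](O[Si](C)(C)C(C)(C)C)[C@@]1(C)O[C@@H]1[C@@H](OC(C)=O)[C@@H](C(C)C)CC[Zn]I
F4 | step 10 | (S)-4-benzyl-3-(3-methylbutanoyl)oxazolidin-2-one | CC(C)CC(=O)N1[C@@H](Cc2ccccc2)COC1=O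
F5 | step 10 | anti-aldol adduct of F4 and 11, C6 trimethylsilyl ether | I/C(C)=C/C[C@H](O[Si](C)(C)C(C)(C)C)/C(C)=C/[C@@H](O[Si](C)(C)C)[C@@H](C(C)C)C(=O)N1[C@@H](Cc2ccccc2)COC1=O
F6 | step 10 | anti-aldol adduct, C6 hydroxyl free | I/C(C)=C/C[C@H](O[Si](C)(C)C(C)(C)C)/C(C)=C/[C@@H](O)[C@@H](C(C)C)C(=O)N1[C@@H](Cc2ccccc2)COC1=O
F7 | step 10 | anti-aldol adduct, C6 triethylsilyl ether | I/C(C)=C/C[C@H](O[Si](C)(C)C(C)(C)C)/C(C)=C/[C@@H](O[Si](CC)(CC)CC)[C@@H](C(C)C)C(=O)N1[C@@H](Cc2ccccc2)COC1=O
F8 | step 10 | C8 primary alcohol, C6 triethylsilyl ether | I/C(C)=C/C[C@H](O[Si](C)(C)C(C)(C)C)/C(C)=C/[C@@H](O[Si](CC)(CC)CC)[C@@H](C(C)C)CO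
F9 | step 10 | C8 aldehyde, C6 triethylsilyl ether | I/C(C)=C/C[C@H](O[Si](C)(C)C(C)(C)C)/C(C)=C/[C@@H](O[Si](CC)(CC)CC)[C@@H](C(C)C)C=O
F10 | step 10 | 6-O-triethylsilyl ether of 17 | I/C(C)=C/C[C@H](O[Si](C)(C)C(C)(C)C)/C(C)=C/[C@@H](O[Si](CC)(CC)CC)[C@@H](C(C)C)C=C
F11 | step 11 | C4–C5 epoxy alcohol from 10 (C6 primary alcohol) | I/C(C)=C/C[C@H](O[Si](C)(C)C(C)(C)C)[C@@]1(C)O[C@@H]1CO
F12 | step 11 | C4–C5 epoxy aldehyde (C6 aldehyde) | I/C(C)=C/C[C@H](O[Si](C)(C)C(C)(C)C)[C@@]1(C)O[C@@H]1C=O
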